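## Retrosynthetic overview

1. Target 17 ⇐ opening of aryl lactone 16 ⇐ ligand-controlled CuH 1,4-reduction of coumarin 15 (sets the side-chain centre).
2. 15 ⇐ O-methylation and aromatic Claisen shift of reverse-prenyl ether 13 ⇐ Pd-catalysed O-allylation of phenol 9 with carbonate 12.
3. 9 ⇐ removal of the C10 oxygen from trans-chromanone 7 ⇐ key ring closure O7–C8: enantioselective 6-endo oxa-Michael addition in tigloyl phenol 5 (C8 set in the C–O bond formation, C9 by equilibration).
4. 5 ⇐ C8 Friedel–Crafts tigloylation of coumarin 3 ⇐ Pechmann condensation of phloroglucinol 1 with β-keto ester 2.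
5. Ring order: pyranone ring first (Pechmann), dihydropyran ring second (C–O closure), pyranone ring opened last.

Assumption: the catalyst antipodes written in steps 3 and 8 are taken to be the ones that give the (8S) and (4R) centres; if a first run shows the opposite sense, the mirror-image catalyst is used.

Locants: tricyclic intermediates are numbered as pyrano[2,3-f]chromenes (O1, C2 lactone carbonyl, C4 propyl, C5, C6, O7, C8, C9, C10). C8 and C9 become C2 and C3 of the chroman in the target.

## Route

Step 1
Reactants: 1 phloroglucinol; 2 ethyl 3-oxohexanoate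
Product: 3 5,7-dihydroxy-4-propyl-2H-chromen-2-one
Conditions: conc. H2SO4, 90 °C, 2 h; ice water, filter
Reagents that add atoms: none
Why: Pechmann condensation (transesterification, ring-closing hydroxyalkylation, dehydration) on the threefold-symmetric triol gives a single coumarin and creates no stereocentre.

Step 2
Reactants: 3 5,7-dihydroxy-4-propyl-2H-chromen-2-one; 4 tigloyl chloride
Product: 5 5,7-dihydroxy-8-[(2E)-2-methylbut-2-enoyl]-4-propyl-2H-chromen-2-one
Conditions: AlCl3 (3.5 equiv), PhNO2/1,2-dichloroethane, 70 °C, 3 h; ice/1 M HCl; crystallise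
Reagents that add atoms: none
Why: Friedel–Crafts acylation of 5,7-dihydroxy-4-alkylcoumarins goes mainly to C8 (ortho to 7-OH, para to 5-OH), and the aluminium chelate of the o-acylphenoxide holds the carbonyl syn to the oxygen so the ring cannot close early; no stereocentre is formed.

Step 3
Reactants: 5 5,7-dihydroxy-8-[(2E)-2-methylbut-2-enoyl]-4-propyl-2H-chromen-2-one
Product: 7 (8S,9S)-5-hydroxy-8,9-dimethyl-4-propyl-8,9-dihydro-2H,10H-pyrano[2,3-f]chromene-2,10-dione, via cis-chromanone 6 (not isolated)
Conditions: (R)-N-triflyl phosphoramide of 3,3'-bis(2,4,6-triisopropylphenyl)-BINOL (10 mol %), toluene, 5 Å MS, 25 °C, 48 h; then 60 °C, 6 h; crystallise the trans isomer, re-equilibrate the mother liquor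
Reagents that add atoms: none
Why: Proposed new method: an enantioselective, acid-mode 6-endo oxa-Michael ring closure in which the chiral N-triflyl phosphoramide protonates the electron-rich tigloyl carbonyl (breaking the 7-OH···O=C chelate that otherwise locks the unreactive rotamer), its anion then binds both the hydroxyallyl cation and the 7-OH in a contact ion pair so that the phenol oxygen adds to one face of the β-carbon and forms the O7–C8 bond with (8S) configuration, and the same acid afterwards equilibrates the enolisable C9 through the enol to the more stable trans (9S) epimer (modest preference, estimated about 5:1) without touching C8 because aryloxide is not expelled under acid, the closest known reactions being the cinchona-amine-catalysed (base-mode, cis-selective) intramolecular oxa-Michael addition of o-tigloylphenols, chiral phosphoric acid oxa-Michael cyclisations onto unsaturated thioesters and the chiral phosphoramide ion-pair cyclisation of o-hydroxyphenyl allylic alcohols to 2H-chromenes.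

Step 4
Reactants: 7 (8S,9S)-5-hydroxy-8,9-dimethyl-4-propyl-8,9-dihydro-2H,10H-pyrano[2,3-f]chromene-2,10-dione
Product: 9 (8S,9R)-5-hydroxy-8,9-dimethyl-4-propyl-9,10-dihydro-2H,8H-pyrano[2,3-f]chromen-2-one, via C10 carbinol 8 (not isolated)
Conditions: NaBH4, CeCl3·7H2O, MeOH/THF, −20 → 0 °C; aq. NH4Cl work-up; then slow addition of the crude carbinol to Et3SiH (10 equiv), TFA (3 equiv), CH2Cl2, −40 → 0 °C
Reagents that add atoms: none
Why: Carbonyl reduction followed by ionic hydrogenation (the benzylic cation stabilised by the para-OH and two ortho oxygens is trapped by silane hydride) removes the C10 oxygen, while the electron-poor coumarin enoate is inert to both reagents and C8/C9 are not involved (the C9 descriptor changes from S to R only because C10 loses priority).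

Step 5
Reactants: 10 2-methylbut-3-en-2-ol; 11 di-tert-butyl dicarbonate
Product: 12 tert-butyl 2-methylbut-3-en-2-yl carbonate
Conditions: n-BuLi (1.05 equiv), THF, −78 °C; Boc2O, −78 → 0 °C; H2O; distil
Reagents that add atoms: none
Why: O-acylation of the lithium tertiary alkoxide with Boc2O (carbonate formation) gives the allyl donor; no stereocentre.

Step 6
Reactants: 9 (8S,9R)-5-hydroxy-8,9-dimethyl-4-propyl-9,10-dihydro-2H,8H-pyrano[2,3-f]chromen-2-one; 12 tert-butyl 2-methylbut-3-en-2-yl carbonate
Product: 13 (8S,9R)-8,9-dimethyl-5-[(2-methylbut-3-en-2-yl)oxy]-4-propyl-9,10-dihydro-2H,8H-pyrano[2,3-f]chromen-2-one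
Conditions: Pd(PPh3)4 (5 mol %), THF, 0 °C → rt, 3 h; filter through silica
Reagents that add atoms: none
Why: Tsuji–Trost decarboxylative allylic etherification under neutral conditions, in which the phenoxide attacks the more substituted terminus of the 1,1-dimethylallyl-palladium cation under kinetic control to give the tertiary (reverse-prenyl) ether; stereocentres untouched.

Step 7
Reactants: 13 (8S,9R)-8,9-dimethyl-5-[(2-methylbut-3-en-2-yl)oxy]-4-propyl-9,10-dihydro-2H,8H-pyrano[2,3-f]chromen-2-one
Product: 15 (8S,9R)-5-methoxy-8,9-dimethyl-6-(3-methylbut-2-en-1-yl)-4-propyl-9,10-dihydro-2H,8H-pyrano[2,3-f]chromen-2-one, via 6-prenyl phenol 14 (not isolated)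
Conditions: DMF, 120 °C, 3 h; then 25 °C, K2CO3 (3 equiv), MeI (3 equiv), 12 h
Reagents that add atoms: methyl iodide, CI
Why: Aromatic Claisen [3,3] rearrangement delivers the allyl terminus to the only free ortho carbon (C6) as the normal prenyl group, and the freed phenoxide is O-methylated (Williamson) in the same pot; stereocentres untouched.

Step 8
Reactants: 15 (8S,9R)-5-methoxy-8,9-dimethyl-6-(3-methylbut-2-en-1-yl)-4-propyl-9,10-dihydro-2H,8H-pyrano[2,3-f]chromen-2-one
Product: 17 (3R)-3-[(2S,3R)-5-hydroxy-7-methoxy-2,3-dimethyl-8-(3-methylbut-2-en-1-yl)-3,4-dihydro-2H-chromen-6-yl]hexanoic acid, via dihydrocoumarin 16 (not isolated)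
Conditions: Cu(OAc)2·H2O (5 mol %), (S)-DTBM-SEGPHOS (5.5 mol %), (EtO)2MeSiH (2.5 equiv), t-BuOH (1.5 equiv), toluene, 0 → 25 °C; then LiOH·H2O (6 equiv), THF/MeOH/H2O, 25 °C; 1 M HCl to pH 4–5 at 0 °C, extract cold
Reagents that add atoms: lithium hydroxide (aqueous), [Li+].[OH-]
Why: Asymmetric CuH conjugate reduction adds hydride to one face of the β,β-disubstituted enoate under ligand control to set C4 as (R) independently of the remote chroman centres and leaves the unconjugated prenyl olefin alone, after which saponification of the aryl lactone and cold, mild acidification give the hydroxy acid without relactonisation.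

## Compound list

1 | phloroglucinol (benzene-1,3,5-triol) | Oc1cc(O)cc(O)c1 | starting material
2 | ethyl 3-oxohexanoate | CCCC(=O)CC(=O)OCC | starting material
3 | 5,7-dihydroxy-4-propyl-2H-chromen-2-one | CCCC1=CC(=O)Oc2cc(O)cc(O)c12 | intermediate
4 | (2E)-2-methylbut-2-enoyl chloride (tigloyl chloride) | C/C=C(\C)C(=O)Cl | starting material
5 | 5,7-dihydroxy-8-[(2E)-2-methylbut-2-enoyl]-4-propyl-2H-chromen-2-one | CCCC1=CC(=O)Oc2c1c(O)cc(O)c2C(=O)/C(C)=C/C | intermediate
6 | (8S,9R)-5-hydroxy-8,9-dimethyl-4-propyl-8,9-dihydro-2H,10H-pyrano[2,3-f]chromene-2,10-dione (cis-chromanone; not isolated) | CCCC1=CC(=O)Oc2c1c(O)cc1O[C@@H](C)[C@@H](C)C(=O)c12 | intermediate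
7 | (8S,9S)-5-hydroxy-8,9-dimethyl-4-propyl-8,9-dihydro-2H,10H-pyrano[2,3-f]chromene-2,10-dione (trans-chromanone) | CCCC1=CC(=O)Oc2c1c(O)cc1O[C@@H](C)[C@H](C)C(=O)c12 | intermediate
8 | (8S,9R,10R)-5,10-dihydroxy-8,9-dimethyl-4-propyl-9,10-dihydro-2H,8H-pyrano[2,3-f]chromen-2-one (major C10 epimer; not isolated) | CCCC1=CC(=O)Oc2c1c(O)cc1O[C@@H](C)[C@H](C)[C@@H](O)c12 | intermediate
9 | (8S,9R)-5-hydroxy-8,9-dimethyl-4-propyl-9,10-dihydro-2H,8H-pyrano[2,3-f]chromen-2-one | CCCC1=CC(=O)Oc2c1c(O)cc1O[C@@H](C)[C@H](C)Cc12 | intermediate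
10 | 2-methylbut-3-en-2-ol | CC(C)(O)C=C | starting material
11 | di-tert-butyl dicarbonate | CC(C)(C)OC(=O)OC(=O)OC(C)(C)C | starting material
12 | tert-butyl 2-methylbut-3-en-2-yl carbonate | CC(C)(C)OC(=O)OC(C)(C)C=C | intermediate
13 | (8S,9R)-8,9-dimethyl-5-[(2-methylbut-3-en-2-yl)oxy]-4-propyl-9,10-dihydro-2H,8H-pyrano[2,3-f]chromen-2-one | CCCC1=CC(=O)Oc2c1c(OC(C)(C)C=C)cc1O[C@@H](C)[C@H](C)Cc12 | intermediate
14 | (8S,9R)-5-hydroxy-8,9-dimethyl-6-(3-methylbut-2-en-1-yl)-4-propyl-9,10-dihydro-2H,8H-pyrano[2,3-f]chromen-2-one (not isolated) | CCCC1=CC(=O)Oc2c1c(O)c(CC=C(C)C)c1O[C@@H](C)[C@H](C)Cc12 | intermediate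
15 | (8S,9R)-5-methoxy-8,9-dimethyl-6-(3-methylbut-2-en-1-yl)-4-propyl-9,10-dihydro-2H,8H-pyrano[2,3-f]chromen-2-one | CCCC1=CC(=O)Oc2c1c(OC)c(CC=C(C)C)c1O[C@@H](C)[C@H](C)Cc12 | intermediate
16 | (4R,8S,9R)-5-methoxy-8,9-dimethyl-6-(3-methylbut-2-en-1-yl)-4-propyl-3,4,9,10-tetrahydro-2H,8H-pyrano[2,3-f]chromen-2-one (not isolated) | CCC[C@@H]1CC(=O)Oc2c1c(OC)c(CC=C(C)C)c1O[C@@H](C)[C@H](C)Cc12 | intermediate
17 | (3R)-3-[(2S,3R)-5-hydroxy-7-methoxy-2,3-dimethyl-8-(3-methylbut-2-en-1-yl)-3,4-dihydro-2H-chromen-6-yl]hexanoic acid (CNP0275989.1) | CCC[C@H](CC(=O)O)c1c(O)c2c(c(CC=C(C)C)c1OC)O[C@@H](C)[C@H](C)C2 | target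

## Step count and risks

Total step count: 8. Longest linear sequence: 7 (steps 1–4 and 6–8; step 5 prepares the allyl carbonate).

Steps most likely to fail:

Step 3 (the new acid-mode oxa-Michael closure). The level of face selectivity, the background racemic closure and the trans:cis ratio at equilibrium are all untested. The fallback uses known chemistry, sets out from 5 and comes back at 7. Quinidine (20–30 mol %) in chlorobenzene at room temperature effects the established cinchona-amine-catalysed intramolecular oxa-Michael addition of the o-tigloylphenol. It gives, after chromatography, cis-chromanone 6, here isolated, so this fallback makes no compound outside the list (F0). The known MgI2-assisted epimerisation at C9 then converts 6 into 7, and the ee is raised by recrystallisation.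

Step 4 (ionic deoxygenation). The benzylic cation can lose H-9 to give a chromene, which would scramble C9, or it can alkylate the free C6–H of a second molecule. The fallback avoids any carbocation, sets out from 7 and comes back at 9. Condensation with tosylhydrazide (EtOH, cat. TsOH, 70 °C) gives the tosylhydrazone of 7, N'-[(8S,9R)-5-hydroxy-8,9-dimethyl-2-oxo-4-propyl-8,9-dihydro-2H,10H-pyrano[2,3-f]chromen-10-ylidene]-4-methylbenzenesulfonohydrazide F1. This is reduced with catecholborane and then NaOAc·3H2O in warm CHCl3 (alkyldiazene route) to 9.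

Step 8 (asymmetric CuH reduction). The β-carbon is crowded by the peri 5-OMe and the propyl group, so the reduction may be slow or poorly face-selective. The fallback gives up catalyst control, sets out from 15 and comes back at 17. Mg turnings in MeOH reduce the enoate by electron transfer and methanolyse the aryl lactone. This gives methyl (3RS)-3-[(2S,3R)-5-hydroxy-7-methoxy-2,3-dimethyl-8-(3-methylbut-2-en-1-yl)-3,4-dihydro-2H-chromen-6-yl]hexanoate F2 as a roughly 1:1 mixture of C3 epimers. LiOH saponification and cold acidification give 17 together with its (3S)-epimer, (3S)-3-[(2S,3R)-5-hydroxy-7-methoxy-2,3-dimethyl-8-(3-methylbut-2-en-1-yl)-3,4-dihydro-2H-chromen-6-yl]hexanoic acid F3. F3 is a diastereomer of 17 and is removed by preparative HPLC.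

Further compounds

F0 | step 3 | none | none
F1 | step 4 | N'-[(8S,9R)-5-hydroxy-8,9-dimethyl-2-oxo-4-propyl-8,9-dihydro-2H,10H-pyrano[2,3-f]chromen-10-ylidene]-4-methylbenzenesulfonohydrazide | CCCC1=CC(=O)Oc2c1c(O)cc1O[C@@H](C)[C@H](C)C(=NNS(=O)(=O)c3ccc(C)cc3)c12
F2 | step 8 | methyl (3RS)-3-[(2S,3R)-5-hydroxy-7-methoxy-2,3-dimethyl-8-(3-methylbut-2-en-1-yl)-3,4-dihydro-2H-chromen-6-yl]hexanoate | CCCC(CC(=O)OC)c1c(O)c2c(c(CC=C(C)C)c1OC)O[C@@H](C)[C@H](C)C2
F3 | step 8 | (3S)-3-[(2S,3R)-5-hydroxy-7-methoxy-2,3-dimethyl-8-(3-methylbut-2-en-1-yl)-3,4-dihydro-2H-chromen-6-yl]hexanoic acid | CCC[C@@H](CC(=O)O)c1c(O)c2c(c(CC=C(C)C)c1OC)O[C@@H](C)[C@H](C)C2
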